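**Retrosynthetic overview**
- The target comes from hydrogenolysis of its catechol bis-benzyl ether.
- The C3–CH2Ar bond and the C3 stereocentre come from anti-alkylation of the dianion of an α-hydroxy-β-benzyl lactone with a 3,4-bis(benzyloxy)benzyl chloride.
- The α-hydroxy lactone comes from enolate hydroxylation of (R)-β-(3,4-dimethoxybenzyl)-γ-butyrolactone.
- Key step: that lactone comes from a catalytic enantioselective, desymmetrising Baeyer–Villiger ring expansion of 3-(3,4-dimethoxybenzyl)cyclobutanone, which sets C4.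
- Ring order: both arenes come from catechol, the cyclobutanone ring is bought as 3-oxocyclobutanecarboxylic acid (joined to veratrole by Friedel–Crafts acylation, then deoxygenated), and the lactone is the only ring made.

Assumption: only species generated as a separate stage, or central to the mechanism of the new step, are numbered as non-isolated intermediates; transient species inside a single operation are not.

**Step 1**
Reactants: 1 catechol
Product: 2 1,2-dimethoxybenzene
Conditions: MeI (2.5 equiv), K2CO3, acetone, reflux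
Reagents that add atoms: iodomethane, CI
Why: Williamson ether synthesis methylates both phenoxide oxygens; no stereocentre is involved.

**Step 2**
Reactants: 2 1,2-dimethoxybenzene; 3 3-oxocyclobutane-1-carboxylic acid
Product: 5 3-(3,4-dimethoxybenzoyl)cyclobutan-1-one, via mixed anhydride 4 (not isolated)
Conditions: 3, (CF3CO)2O, CH2Cl2, 0 °C; then 2, 85% H3PO4 (cat.), rt
Reagents that add atoms: none
Why: Friedel–Crafts acylation by the acyl trifluoroacetate occurs only para to a methoxy group of the activated arene; the product is achiral because the substituted ring carbon carries two identical arms.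

**Step 3**
Reactants: 5 3-(3,4-dimethoxybenzoyl)cyclobutan-1-one
Product: 6 3-(3,4-dimethoxybenzyl)cyclobutan-1-one
Conditions: H2 (3 atm), 10% Pd/C, AcOH, HClO4 (cat.), rt
Reagents that add atoms: none
Why: Pd-catalysed benzylic hydrogenolysis converts the electron-rich aryl ketone C=O into CH2 under acid, while the non-benzylic cyclobutanone is not reduced on Pd; 6 is prochiral.

**Step 4**
Reactants: 6 3-(3,4-dimethoxybenzyl)cyclobutan-1-one
Product: 8 (R)-4-(3,4-dimethoxybenzyl)dihydrofuran-2(3H)-one, via silyl Criegee adduct 7 (not isolated)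
Conditions: chiral IDPi (imidodiphosphorimidate) acid (2 mol%, the antipode that gives R), Me3SiOOSiMe3 (1.3 equiv), CH2Cl2, −60 °C; then aq. Na2S2O3/NaHCO3
Reagents that add atoms: bis(trimethylsilyl) peroxide, C[Si](C)(C)OO[Si](C)(C)C
Why: Proposed new method: a counteranion-directed silylium-catalysed Baeyer–Villiger ring expansion, in which the peroxide silylates the IDPi acid, the Me3Si+/IDPi– pair activates the strained ketone, the silyl peroxide adds to give Criegee adduct 7, and silylation of its distal peroxide oxygen inside the confined chiral anion lets only one of the two enantiotopic ring CH2 groups lie antiperiplanar to the O–O bond and migrate with loss of (Me3Si)2O, so that prochiral C3 of 6 becomes the (R)-configured β-carbon of 8 (C4 of the target); the closest known reactions are the achiral Me3SiOTf-catalysed Baeyer–Villiger oxidation with bis(trimethylsilyl) peroxide and the chiral phosphoric acid/H2O2 desymmetrisation of 3-substituted cyclobutanones.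

**Step 5**
Reactants: 8 (R)-4-(3,4-dimethoxybenzyl)dihydrofuran-2(3H)-one
Product: 10 (3R,4S)-4-(3,4-dimethoxybenzyl)-3-hydroxydihydrofuran-2(3H)-one, via potassium enolate 9 (not isolated)
Conditions: KHMDS (1.1 equiv), THF, −78 °C; then (±)-3-phenyl-2-(phenylsulfonyl)oxaziridine, −78 °C; AcOH quench
Reagents that add atoms: 3-phenyl-2-(phenylsulfonyl)oxaziridine, O=S(=O)(N1OC1c1ccccc1)c1ccccc1
Why: Davis enolate hydroxylation delivers oxygen anti to the C4 benzyl group (trans product); the C3 configuration does not matter because it is erased in step 8.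

**Step 6**
Reactants: 1 catechol
Product: 11 1,2-bis(benzyloxy)benzene
Conditions: BnBr (2.2 equiv), K2CO3, DMF, 60 °C
Reagents that add atoms: benzyl bromide, BrCc1ccccc1
Why: Williamson ether synthesis; the benzyl ethers tolerate mild Lewis acid and LDA and are later removed without touching the methyl ethers.

**Step 7**
Reactants: 11 1,2-bis(benzyloxy)benzene
Product: 12 1,2-bis(benzyloxy)-4-(chloromethyl)benzene
Conditions: MeOCH2Cl (3 equiv), ZnCl2 (10 mol%), CH2Cl2, 0 °C, short contact time
Reagents that add atoms: chloromethyl methyl ether, COCCl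
Why: Blanc-type chloromethylation (electrophilic aromatic substitution) occurs para to an alkoxy group of the 1,2-dialkoxyarene, the same position that veratrole uses.

**Step 8**
Reactants: 10 (3R,4S)-4-(3,4-dimethoxybenzyl)-3-hydroxydihydrofuran-2(3H)-one; 12 1,2-bis(benzyloxy)-4-(chloromethyl)benzene
Product: 14 (3S,4S)-3-[3,4-bis(benzyloxy)benzyl]-4-(3,4-dimethoxybenzyl)-3-hydroxydihydrofuran-2(3H)-one, via dilithium enediolate 13 (not isolated)
Conditions: LDA (2.1 equiv), THF–DMPU, −78 °C; then 12, −78 → −20 °C; AcOH quench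
Reagents that add atoms: none
Why: C-alkylation of the α-hydroxy lactone dianion (the enediolate alkylation used for wikstromol-type lignans) takes place on the face of the planar enediolate anti to the C4 benzyl group, giving trans benzyl groups with OH cis to the C4 substituent, i.e. (3S,4S).

**Step 9**
Reactants: 14 (3S,4S)-3-[3,4-bis(benzyloxy)benzyl]-4-(3,4-dimethoxybenzyl)-3-hydroxydihydrofuran-2(3H)-one
Product: 15 (3S,4S)-3-(3,4-dihydroxybenzyl)-4-(3,4-dimethoxybenzyl)-3-hydroxydihydrofuran-2(3H)-one
Conditions: H2 (1 atm), 10% Pd/C, EtOAc–MeOH, rt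
Reagents that add atoms: none
Why: Hydrogenolysis cleaves the two aryl benzyl ethers only; methyl ethers, lactone, tertiary alcohol and both stereocentres are untouched.

**Compound list**
1 | catechol (benzene-1,2-diol) | Oc1ccccc1O | starting material
2 | 1,2-dimethoxybenzene | COc1ccccc1OC | intermediate
3 | 3-oxocyclobutane-1-carboxylic acid | O=C1CC(C(=O)O)C1 | starting material
4 | 3-oxocyclobutanecarboxylic trifluoroacetic anhydride | O=C1CC(C(=O)OC(=O)C(F)(F)F)C1 | intermediate
5 | 3-(3,4-dimethoxybenzoyl)cyclobutan-1-one | COc1ccc(C(=O)C2CC(=O)C2)cc1OC | intermediate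
6 | 3-(3,4-dimethoxybenzyl)cyclobutan-1-one | COc1ccc(CC2CC(=O)C2)cc1OC | intermediate
7 | 3-(3,4-dimethoxybenzyl)-1-(trimethylsilyloxy)-1-(trimethylsilylperoxy)cyclobutane (cis/trans, achiral) | COc1ccc(CC2CC(O[Si](C)(C)C)(OO[Si](C)(C)C)C2)cc1OC | intermediate
8 | (R)-4-(3,4-dimethoxybenzyl)dihydrofuran-2(3H)-one | COc1ccc(C[C@H]2COC(=O)C2)cc1OC | intermediate
9 | potassium (R)-4-(3,4-dimethoxybenzyl)-4,5-dihydrofuran-2-olate | COc1ccc(C[C@H]2COC([O-])=C2)cc1OC.[K+] | intermediate
10 | (3R,4S)-4-(3,4-dimethoxybenzyl)-3-hydroxydihydrofuran-2(3H)-one | COc1ccc(C[C@H]2COC(=O)[C@@H]2O)cc1OC | intermediate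
11 | 1,2-bis(benzyloxy)benzene | c1ccc(COc2ccccc2OCc2ccccc2)cc1 | intermediate
12 | 1,2-bis(benzyloxy)-4-(chloromethyl)benzene | ClCc1ccc(OCc2ccccc2)c(OCc2ccccc2)c1 | intermediate
13 | dilithium (S)-4-(3,4-dimethoxybenzyl)-4,5-dihydrofuran-2,3-bis(olate) | COc1ccc(C[C@H]2COC([O-])=C2[O-])cc1OC.[Li+].[Li+] | intermediate
14 | (3S,4S)-3-[3,4-bis(benzyloxy)benzyl]-4-(3,4-dimethoxybenzyl)-3-hydroxydihydrofuran-2(3H)-one | COc1ccc(C[C@H]2COC(=O)[C@]2(O)Cc2ccc(OCc3ccccc3)c(OCc3ccccc3)c2)cc1OC | intermediate
15 | (3S,4S)-3-(3,4-dihydroxybenzyl)-4-(3,4-dimethoxybenzyl)-3-hydroxydihydrofuran-2(3H)-one | COc1ccc(C[C@H]2COC(=O)[C@]2(O)Cc2ccc(O)c(O)c2)cc1OC | target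

**Step count and risks**
Total steps: 9. Longest linear sequence: 7 (steps 1–5, 8, 9).

The three steps most likely to fail are steps 4, 8 and 7.

Step 4 is the new ring expansion. It may give insufficient ee, and the silylium/peroxide pair could hydroxylate the electron-rich arene. The fallback uses known chemistry and drops the oxidative ring expansion. It sets out from 6: enantioselective deprotonation with a chiral lithium amide (lithium bis(1-phenylethyl)amide, enantiomer chosen for R) and in situ Me3SiCl in THF at −100 °C gives (R)-{[3-(3,4-dimethoxybenzyl)cyclobut-1-en-1-yl]oxy}trimethylsilane F1. Ozonolysis (O3, CH2Cl2–MeOH, −78 °C) with NaBH4 work-up gives (R)-3-(3,4-dimethoxybenzyl)-4-hydroxybutanoic acid F2, which lactonises on acidification and comes back to the route at 8.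

Step 8 may suffer from O-alkylation, low conversion of the dianion or a poor diastereomer ratio. The fallback replaces alkylation by aldol addition and reductive removal of the extra hydroxyl. It sets out from 10 and 12: Kornblum oxidation of 12 (DMSO, NaHCO3) gives 3,4-bis(benzyloxy)benzaldehyde F5. Addition of enediolate 13 to F5, again anti to the C4 substituent, gives (3R,4S)-3-{[3,4-bis(benzyloxy)phenyl](hydroxy)methyl}-4-(3,4-dimethoxybenzyl)-3-hydroxydihydrofuran-2(3H)-one F6 as a mixture of carbinol epimers. One hydrogenolysis (H2, Pd/C, AcOH, cat. HClO4) removes the benzylic hydroxyl and both benzyl ethers, and the route is rejoined at 15.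

Step 7 may give diarylmethane by over-alkylation or partial loss of benzyl ethers. The fallback builds the benzylic carbon through an aryl metal instead of electrophilic substitution with a C1 electrophile. It sets out from 11: bromination (NBS, MeCN) gives 1,2-bis(benzyloxy)-4-bromobenzene F3. Bromine–lithium exchange (n-BuLi, THF, −78 °C) and trapping with paraformaldehyde gives [3,4-bis(benzyloxy)phenyl]methanol F4, which conc. HCl/CH2Cl2 converts into 12, where the route is rejoined.

**Further compounds**
F1 | step 4 | (R)-{[3-(3,4-dimethoxybenzyl)cyclobut-1-en-1-yl]oxy}trimethylsilane | COc1ccc(C[C@H]2C=C(O[Si](C)(C)C)C2)cc1OC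
F2 | step 4 | (R)-3-(3,4-dimethoxybenzyl)-4-hydroxybutanoic acid | COc1ccc(C[C@@H](CO)CC(=O)O)cc1OC
F3 | step 7 | 1,2-bis(benzyloxy)-4-bromobenzene | Brc1ccc(OCc2ccccc2)c(OCc2ccccc2)c1
F4 | step 7 | [3,4-bis(benzyloxy)phenyl]methanol | OCc1ccc(OCc2ccccc2)c(OCc2ccccc2)c1
F5 | step 8 | 3,4-bis(benzyloxy)benzaldehyde | O=Cc1ccc(OCc2ccccc2)c(OCc2ccccc2)c1
F6 | step 8 | (3R,4S)-3-{[3,4-bis(benzyloxy)phenyl](hydroxy)methyl}-4-(3,4-dimethoxybenzyl)-3-hydroxydihydrofuran-2(3H)-one (carbinol epimers) | COc1ccc(C[C@H]2COC(=O)[C@]2(O)C(O)c2ccc(OCc3ccccc3)c(OCc3ccccc3)c2)cc1OC
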